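**Strategy.** The cyclohexane (C1 = CMe2, C2 = CHBr, C3 = CH2, C4 and C6 = CHCl, C5 = alkylidene carbon; C7, C8 = side chain) is cut between C3–C4 and C6–C1 into a prenyl unit and a five-carbon unit. In one flask, prenyl pinacolboronate adds through C1 to the free aldehyde of a cis-formylacrylate whose second aldehyde is an acylal; the cis ester closes a butenolide, and TiBr4 triggers a bromide-terminated Prins closure. The step exploits the 1,3,5-array C2–Br, C4–O, C6–O on the six-membered ring and the cis relation of C8 to C6, locked as the lactone. Inversion of both carbinols to chlorides and bromide exchange at C8 finish.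

Key step: step 4

Assumption: (S)-TRIP is taken to give the (4S)-carbinol of 6, by analogy with the sense of induction known for aryl and alkenyl aldehydes; if the sense proves reversed, (R)-TRIP is used.

Step 1
Reactants: 1 furan-3-carbaldehyde
Product: 2 (furan-3-yl)methanediyl diacetate
Conditions: Ac2O, H2SO4 (cat.), 0 to 23 °C
Reagents that add atoms: acetic anhydride, CC(=O)OC(C)=O
Why: Acid-catalysed acylal formation masks the future C4 aldehyde in a form that should tolerate singlet oxygen, mild base and allylboration, and that a Lewis acid can later ionise with retention of one acetoxy group.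

Step 2
Reactants: 2 (furan-3-yl)methanediyl diacetate
Product: 3 (2-hydroxy-5-oxo-2,5-dihydrofuran-3-yl)methanediyl diacetate
Conditions: O2, hν (visible), meso-tetraphenylporphyrin (cat.), iPr2NEt, CH2Cl2, −78 °C
Reagents that add atoms: dioxygen, O=O
Why: Singlet-oxygen [4+2] cycloaddition to the furan, then amine-mediated Kornblum–DeLaMare opening of the endoperoxide in which the hindered base removes the bridgehead hydrogen remote from the substituent, should give the 4-substituted 5-hydroxybutenolide regioselectively; the new lactol centre is labile, forms as a mixture and is lost in step 3.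

Step 3
Reactants: 3 (2-hydroxy-5-oxo-2,5-dihydrofuran-3-yl)methanediyl diacetate
Product: 4 methyl (2E)-4,4-bis(acetyloxy)-3-formylbut-2-enoate (ester cis to the formyl group)
Conditions: KHCO3, MeI, DMF, 0 °C, dark
Reagents that add atoms: iodomethane, CI
Why: The pseudo-acid is in ring–chain equilibrium with its open carboxylate, whose SN2 O-methylation traps the cis-formylacrylate as the methyl ester and frees the C6 aldehyde with the ester held cis to it (cold, dark and brief to avoid cis–trans isomerisation).

Step 4
Reactants: 4 methyl (2E)-4,4-bis(acetyloxy)-3-formylbut-2-enoate, 5 4,4,5,5-tetramethyl-2-(3-methylbut-2-en-1-yl)-1,3,2-dioxaborolane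
Product: 8 (4R,6S,7aR)-6-bromo-7,7-dimethyl-2-oxo-2,4,5,6,7,7a-hexahydro-1-benzofuran-4-yl acetate, via borate adduct 6 (not isolated), via butenolide 7 (not isolated)
Conditions: 5 (1.05 equiv), (S)-3,3′-bis(2,4,6-triisopropylphenyl)-1,1′-binaphthyl-2,2′-diyl hydrogen phosphate [(S)-TRIP, 5 mol %], 4 Å MS, PhMe, −30 °C; then 23 °C; then CH2Cl2, TiBr4 (3 equiv), −78 to −30 °C
Reagents that add atoms: titanium tetrabromide, Br[Ti](Br)(Br)Br
Why: Proposed new method: the phosphoric acid activates 5 by hydrogen bonding and the allylboration runs through a closed chair transition state in which C1 (the gamma carbon of the prenyl unit) attacks the only free aldehyde of 4, so the C6–C1 bond and the configuration at C6 arise under catalyst control, after which the cis ester acylates the new oxygen and 7 forms with the Z relation of C8 to C6 fixed in the ring. TiBr4 then ionises the acylal to an acetoxycarbenium ion at C4 that is captured by the terminal vinyl carbon C3 (closure of the six-membered carbocycle, 6-endo-trig with respect to the alkene, chair-like) while bromide adds anti at C2. The closest known reaction types are the phosphoric-acid-catalysed allylboration of aldehydes with gamma-substituted allyl pinacolboronates and the halide-terminated Prins carbocyclisation of hex-5-enals or their acetals with aluminium and titanium halides; new are the acylal as cation source on a butenolide and the telescoping of both events. C4 and C2 are set by the substrate: the lactone holds the C6–O bond in the plane of the alkylidene unit (equatorial), the acetoxy group takes the outward position of the cation to avoid allylic 1,3-strain (equatorial), and anti addition places bromine equatorial, which should give the all-cis triad. The step needs chemoselectivity (allyl transfer to C6 only, secured by masking C4 as an acylal inert to the boronate), regioselectivity (gamma attack of the boronate; six- rather than five-membered closure through a secondary instead of a primary cation) and suppression of a methyl shift at the neopentylic C2 cation, which the bromide-rich titanate counter-ion held near C4 should secure.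

Step 5
Reactants: 8 (4R,6S,7aR)-6-bromo-7,7-dimethyl-2-oxo-2,4,5,6,7,7a-hexahydro-1-benzofuran-4-yl acetate
Product: 9 (1R,3R,5S)-5-bromo-2-[(Z)-2-hydroxyethylidene]-4,4-dimethylcyclohexane-1,3-diol
Conditions: iBu2AlH (7 equiv), CH2Cl2, −78 to 0 °C; aqueous potassium sodium tartrate
Reagents that add atoms: none
Why: iBu2AlH reduces the butenolide by two 1,2-hydride additions through the lactol to the Z-allylic 1,4-diol and cleaves the acetate reductively, while the secondary bromide and the three stereocentres are untouched and the alkene geometry is inherited from the ring.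

Step 6
Reactants: 9 (1R,3R,5S)-5-bromo-2-[(Z)-2-hydroxyethylidene]-4,4-dimethylcyclohexane-1,3-diol
Product: 10 (1S,3S,4Z,5S)-1-bromo-3,5-dichloro-4-(2-chloroethylidene)-2,2-dimethylcyclohexane
Conditions: PPh3 (4 equiv), Cl3CC(O)CCl3 (6 equiv), CH2Cl2, −20 to 10 °C
Reagents that add atoms: hexachloroacetone, O=C(C(Cl)(Cl)Cl)C(Cl)(Cl)Cl
Why: Appel-type chlorination converts each hydroxyl through its alkoxyphosphonium salt by SN2 attack of chloride without allylic transposition, so the primary carbinol gives the allylic chloride and the two equatorial secondary carbinols C4 and C6 are inverted to the cis-diaxial chlorides trans to bromine.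

Step 7
Reactants: 10 (1S,3S,4Z,5S)-1-bromo-3,5-dichloro-4-(2-chloroethylidene)-2,2-dimethylcyclohexane
Product: 11 (1S,3S,4Z,5S)-1-bromo-4-(2-bromoethylidene)-3,5-dichloro-2,2-dimethylcyclohexane
Conditions: LiBr (5 equiv), acetone, 23 °C
Reagents that add atoms: lithium bromide, [Li+].[Br-]
Why: Finkelstein halide exchange: SN2 displacement by bromide should be much faster at the primary allylic chloride C8 than at the ring-bound secondary chlorides (C6 is also neopentylic), and excess LiBr drives the equilibrium, so the stereocentres are not touched.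

**Compound list**

1 | furan-3-carbaldehyde | O=Cc1ccoc1 | starting material
2 | (furan-3-yl)methanediyl diacetate | CC(=O)OC(OC(C)=O)c1ccoc1 | intermediate
3 | (2-hydroxy-5-oxo-2,5-dihydrofuran-3-yl)methanediyl diacetate (lactol, both configurations) | OC1OC(=O)C=C1C(OC(C)=O)OC(C)=O | intermediate
4 | methyl (2E)-4,4-bis(acetyloxy)-3-formylbut-2-enoate | COC(=O)/C=C(\C=O)C(OC(C)=O)OC(C)=O | intermediate
5 | 4,4,5,5-tetramethyl-2-(3-methylbut-2-en-1-yl)-1,3,2-dioxaborolane | CC(C)=CCB1OC(C)(C)C(C)(C)O1 | starting material
6 | methyl (2E,4S)-3-[bis(acetyloxy)methyl]-5,5-dimethyl-4-[(4,4,5,5-tetramethyl-1,3,2-dioxaborolan-2-yl)oxy]hepta-2,6-dienoate | COC(=O)/C=C(\[C@@H](OB1OC(C)(C)C(C)(C)O1)C(C)(C)C=C)C(OC(C)=O)OC(C)=O | intermediate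
7 | [(2S)-2-(2-methylbut-3-en-2-yl)-5-oxo-2,5-dihydrofuran-3-yl]methanediyl diacetate | C=CC(C)(C)[C@@H]1OC(=O)C=C1C(OC(C)=O)OC(C)=O | intermediate
8 | (4R,6S,7aR)-6-bromo-7,7-dimethyl-2-oxo-2,4,5,6,7,7a-hexahydro-1-benzofuran-4-yl acetate | CC1(C)[C@@H](Br)C[C@@H](OC(C)=O)C2=CC(=O)O[C@@H]12 | intermediate
9 | (1R,3R,5S)-5-bromo-2-[(Z)-2-hydroxyethylidene]-4,4-dimethylcyclohexane-1,3-diol | CC1(C)[C@@H](Br)C[C@@H](O)/C(=C/CO)[C@H]1O | intermediate
10 | (1S,3S,4Z,5S)-1-bromo-3,5-dichloro-4-(2-chloroethylidene)-2,2-dimethylcyclohexane | CC1(C)[C@@H](Br)C[C@H](Cl)/C(=C/CCl)[C@@H]1Cl | intermediate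
11 | (1S,3S,4Z,5S)-1-bromo-4-(2-bromoethylidene)-3,5-dichloro-2,2-dimethylcyclohexane | CC1(C)[C@@H](Br)C[C@H](Cl)/C(=C/CBr)[C@@H]1Cl | target

**Total steps:** 7. **Longest linear sequence:** 7 steps (1 to 11); 5 enters at step 4.

**Steps most likely to fail**

Step 4. The acetoxycarbenium ion may be intercepted by residual boronate, the cyclised C2 cation may collapse by a methyl shift from C1, or ionisation may outrun lactonisation and erode the C4/C6 relation.

Step 6. Once the primary oxygen is activated, the Z-1,4-diol may close to a 2,5-dihydrofuran, and displacement at the neopentylic C6 may give allylic transposition or elimination instead of inversion. The fallback sets out from 9 and comes back at 11. The primary allylic hydroxyl is silylated selectively (TBSCl, imidazole, DMF, 0 °C) to (1R,3R,5S)-5-bromo-2-[(2Z)-2-{[tert-butyl(dimethyl)silyl]oxy}ethylidene]-4,4-dimethylcyclohexane-1,3-diol F1. With no free primary hydroxyl left to cyclise, the two secondary carbinols are chlorinated with inversion (PPh3, hexachloroacetone) to {[(2Z)-2-[(2S,4S,6S)-4-bromo-2,6-dichloro-3,3-dimethylcyclohexylidene]ethyl]oxy}(tert-butyl)dimethylsilane F2. Ph3PBr2 in CH2Cl2 then converts the silyl ether directly into the allylic bromide 11, so step 7 is bypassed as well.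

Step 7. Bromide may also exchange or transpose the secondary allylic chlorides, scrambling C4 or C6, or the equilibrium may stop short of full conversion. The fallback sets out from 10 and comes back at 11. The primary allylic chloride is displaced irreversibly by an oxygen nucleophile (CsOAc, DMF, 23 °C) to (2Z)-2-[(2S,4S,6S)-4-bromo-2,6-dichloro-3,3-dimethylcyclohexylidene]ethyl acetate F3. The acetate is cleaved reductively under non-basic conditions (iBu2AlH, CH2Cl2, −78 °C) to (2Z)-2-[(2S,4S,6S)-4-bromo-2,6-dichloro-3,3-dimethylcyclohexylidene]ethan-1-ol F4. Appel bromination (CBr4, PPh3, CH2Cl2, 0 °C) then gives 11.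

**Further compounds**

F1 | step 6 | (1R,3R,5S)-5-bromo-2-[(2Z)-2-{[tert-butyl(dimethyl)silyl]oxy}ethylidene]-4,4-dimethylcyclohexane-1,3-diol | CC1(C)[C@@H](Br)C[C@@H](O)/C(=C/CO[Si](C)(C)C(C)(C)C)[C@H]1O
F2 | step 6 | {[(2Z)-2-[(2S,4S,6S)-4-bromo-2,6-dichloro-3,3-dimethylcyclohexylidene]ethyl]oxy}(tert-butyl)dimethylsilane | CC1(C)[C@@H](Br)C[C@H](Cl)/C(=C/CO[Si](C)(C)C(C)(C)C)[C@@H]1Cl
F3 | step 7 | (2Z)-2-[(2S,4S,6S)-4-bromo-2,6-dichloro-3,3-dimethylcyclohexylidene]ethyl acetate | CC1(C)[C@@H](Br)C[C@H](Cl)/C(=C/COC(C)=O)[C@@H]1Cl
F4 | step 7 | (2Z)-2-[(2S,4S,6S)-4-bromo-2,6-dichloro-3,3-dimethylcyclohexylidene]ethan-1-ol | CC1(C)[C@@H](Br)C[C@H](Cl)/C(=C/CO)[C@@H]1Cl
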